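The target is cut at its two ester bonds into a differentiated 2,4-diarylcyclobutane-1,3-dicarboxylate and one amino alcohol. Each cis-fused cyclopenta[c]pyridine unit is traced to an open-chain 1,7-enyne carbamate: an intramolecular Pauson–Khand reaction joins C7a to C4a and inserts CO between C5 and C7, so the piperidine ring (N2, C1, C3, C4, C4a, C7a) and the fused cyclopentenone arise in one operation. No skeletal ring is closed afterwards; the cyclobutane is bought and diarylated by directed C–H activation. The step exploits the C6 oxygen flanked by the C7 methyl and the C4a–C7a bond as an enone retron; the C4 methyl controls C4a. Acylation (retention) and Mitsunobu esterification (inversion) of the single 6R alcohol give the two C6-epimeric esters.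

Key step: step 5

Remark on the structure: on the cyclobutane both aryl groups (C2, C4) are cis to the C1 carboxylate and trans to the C3 carboxylate; the C3 ester carries the 6S amino alcohol unit and the C1 ester its 6R epimer. Amino alcohol atoms are numbered as in cyclopenta[c]pyridine (C1, N2, C3, C4, C4a, C5, C6, C7, C7a).

Step 1
Reactants: 1 (R)-3-bromo-2-methylpropan-1-ol; 2 but-2-yn-1-amine
Product: 3 (S)-3-(but-2-yn-1-ylamino)-2-methylpropan-1-ol
Conditions: 2 (3 equiv), K2CO3, MeCN, 70 °C
Reagents that add atoms: none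
Why: SN2 N-alkylation of the primary amine by the primary bromide, with excess amine suppressing dialkylation; the stereocentre is untouched (the descriptor changes only through CIP priorities).

Step 2
Reactants: 3 (S)-3-(but-2-yn-1-ylamino)-2-methylpropan-1-ol
Product: 4 methyl (S)-but-2-yn-1-yl(3-hydroxy-2-methylpropyl)carbamate
Conditions: ClCO2Me, NaHCO3, CH2Cl2/H2O, 0 °C
Reagents that add atoms: methyl chloroformate, COC(=O)Cl
Why: Carbamate formation under Schotten–Baumann conditions, the secondary amine being acylated far faster than the primary alcohol.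

Step 3
Reactants: 4 methyl (S)-but-2-yn-1-yl(3-hydroxy-2-methylpropyl)carbamate
Product: 5 methyl (S)-but-2-yn-1-yl(2-methyl-3-oxopropyl)carbamate
Conditions: DMP (1,1,1-triacetoxy-1,1-dihydro-1,2-benziodoxol-3(1H)-one), CH2Cl2, 0 °C to rt
Reagents that add atoms: none
Why: Hypervalent-iodine oxidation of the primary alcohol to the aldehyde under non-basic conditions, so the α-stereocentre should not epimerize.

Step 4
Reactants: 5 methyl (S)-but-2-yn-1-yl(2-methyl-3-oxopropyl)carbamate
Product: 6 methyl (R)-but-2-yn-1-yl(2-methylbut-3-en-1-yl)carbamate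
Conditions: Ph3PCH3Br, KN(SiMe3)2, THF, −78 to 0 °C
Reagents that add atoms: methyltriphenylphosphonium bromide, C[P+](c1ccccc1)(c1ccccc1)c1ccccc1.[Br-]
Why: Wittig methylenation with the unstabilized ylide at low temperature, where carbonyl addition outruns enolization, turns CHO into the vinyl group and keeps the α-methyl stereocentre (future C4).

Step 5
Reactants: 6 methyl (R)-but-2-yn-1-yl(2-methylbut-3-en-1-yl)carbamate
Product: 8 methyl (4R,4aR)-4,7-dimethyl-6-oxo-1,3,4,4a,5,6-hexahydro-2H-cyclopenta[c]pyridine-2-carboxylate, via alkyne hexacarbonyldicobalt complex 7 (not isolated)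
Conditions: Co2(CO)8 (1.1 equiv), CH2Cl2, rt; then DMSO (6 equiv), 45 °C
Reagents that add atoms: dicobalt octacarbonyl, O=C=[Co](=C=O)(=C=O)(=C=O)[Co](=C=O)(=C=O)(=C=O)=C=O
Why: Co2(CO)8 binds the alkyne of 6 as complex 7; after loss of CO the tethered alkene coordinates and inserts into the Co–C bond of the internal alkyne carbon, then CO inserts and reductive elimination releases the enone (intramolecular Pauson–Khand [2+2+1] cycloaddition, a known reaction of heteroatom-tethered 1,7-enynes). The piperidine ring closes by C7a–C4a bond formation, exo with respect to both the alkyne and the alkene (6-exo), and the cyclopentenone closes when CO links C5 and C7. The only new stereocentre, C4a, is controlled by the allylic C4 methyl group, which should sit pseudo-equatorial in the chair-like transition state of alkene insertion and so end trans to C5 (cis to H4a). Regiochemistry needs no control, because the four-atom tether (C1, N2, C3, C4) allows only the fused cyclopenta[c]pyridinone, and the carbamate favours the folded conformer needed for closure. The enone formed (C6=O, C7=C7a) carries the handles used afterwards to set C7a, C7 and C6.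

Step 6
Reactants: 8 methyl (4R,4aR)-4,7-dimethyl-6-oxo-1,3,4,4a,5,6-hexahydro-2H-cyclopenta[c]pyridine-2-carboxylate
Product: 10 methyl (4R,4aR,7R,7aS)-4,7-dimethyl-6-oxooctahydro-2H-cyclopenta[c]pyridine-2-carboxylate, via 7-epi ketone 9 (not isolated)
Conditions: H2 (4 atm), 10% Pd/C, MeOH, rt; filter; then NaOMe (0.2 equiv), MeOH, rt
Reagents that add atoms: none
Why: Heterogeneous syn hydrogenation adds H2 to the C7=C7a bond from the face of H4a (the other face is covered by C4 of the piperidine ring), setting the cis ring fusion at C7a, and methoxide then equilibrates the α-carbon C7 to the more stable isomer with the methyl trans to C1.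

Step 7
Reactants: 10 methyl (4R,4aR,7R,7aS)-4,7-dimethyl-6-oxooctahydro-2H-cyclopenta[c]pyridine-2-carboxylate
Product: 12 (4R,4aR,6R,7R,7aS)-2,4,7-trimethyloctahydro-1H-cyclopenta[c]pyridin-6-ol, via 6R hydroxy carbamate 11 (not isolated)
Conditions: LiAlH4 (4 equiv), THF, −78 °C, then reflux; aqueous NaOH work-up
Reagents that add atoms: none
Why: Hydride reduction: LiAlH4 should attack the C6 ketone from the convex face (that of H4a and H7a), giving the 6R alcohol with OH trans to the C7 methyl, and at reflux it reduces the methyl carbamate to the N-methyl group.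

Step 8
Reactants: 13 4-iodo-2-methoxyphenol
Product: 14 1-(benzyloxy)-4-iodo-2-methoxybenzene
Conditions: BnBr, K2CO3, DMF, rt
Reagents that add atoms: benzyl bromide, BrCc1ccccc1
Why: Williamson etherification of the phenoxide gives a benzyl ether that survives all later steps and is removed by hydrogenolysis.

Step 9
Reactants: 15 trans-3-(methoxycarbonyl)cyclobutane-1-carboxylic acid; 16 quinolin-8-amine
Product: 17 methyl trans-3-(quinolin-8-ylcarbamoyl)cyclobutane-1-carboxylate
Conditions: DCC, DMAP (cat.), CH2Cl2, 0 °C to rt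
Reagents that add atoms: none
Why: Carbodiimide-mediated amidation installs the N,N-bidentate 8-aminoquinoline directing group without touching the trans ring configuration.

Step 10
Reactants: 17 methyl trans-3-(quinolin-8-ylcarbamoyl)cyclobutane-1-carboxylate; 14 1-(benzyloxy)-4-iodo-2-methoxybenzene
Product: 18 methyl 2,4-bis[4-(benzyloxy)-3-methoxyphenyl]-3-(quinolin-8-ylcarbamoyl)cyclobutane-1-carboxylate (both aryl groups cis to the amide and trans to the ester)
Conditions: Pd(OAc)2 (10 mol%), AgOAc (2.5 equiv), 14 (3 equiv), toluene, 110 °C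
Reagents that add atoms: none
Why: 8-Aminoquinoline-directed palladium-catalysed β-C(sp3)–H arylation with an aryl iodide: the chelated palladacycle can cleave only the two β C–H bonds cis to the amide, so both aryl groups are placed cis to the amide carbon and trans to the ester, which lies on the opposite face.

Step 11
Reactants: 18 methyl 2,4-bis[4-(benzyloxy)-3-methoxyphenyl]-3-(quinolin-8-ylcarbamoyl)cyclobutane-1-carboxylate
Product: 19 N-(tert-butoxycarbonyl) derivative of 18 (Boc on the amide nitrogen)
Conditions: Boc2O (3 equiv), DMAP (0.3 equiv), MeCN, 60 °C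
Reagents that add atoms: di-tert-butyl dicarbonate, CC(C)(C)OC(=O)OC(=O)OC(C)(C)C
Why: N-tert-butoxycarbonylation of the secondary amide under DMAP catalysis twists and activates the amide for nucleophilic cleavage.

Step 12
Reactants: 19 N-(tert-butoxycarbonyl) derivative of 18
Product: 21 2,4-bis[4-(benzyloxy)-3-methoxyphenyl]-3-(methoxycarbonyl)cyclobutane-1-carboxylic acid (acid cis to both aryl groups; methyl ester trans), via peroxy acid 20 (not isolated)
Conditions: LiOH·H2O (2 equiv), 30% H2O2 (5 equiv), THF/H2O, 0 °C; then Na2SO3; then 1 M HCl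
Reagents that add atoms: hydrogen peroxide, OO
Why: Hydroperoxide (an alpha-effect nucleophile) cleaves the activated N-acyl carbamate at the acyl carbon faster than it attacks the hindered methyl ester, sulfite reduces the peroxy acid, and the weakly basic medium should leave the cis arrangement at C1 untouched.

Step 13
Reactants: 21 2,4-bis[4-(benzyloxy)-3-methoxyphenyl]-3-(methoxycarbonyl)cyclobutane-1-carboxylic acid; 12 (4R,4aR,6R,7R,7aS)-2,4,7-trimethyloctahydro-1H-cyclopenta[c]pyridin-6-ol
Product: 23 mixed diester: C3 methyl ester and C1 (4R,4aR,6R,7R,7aS)-2,4,7-trimethyloctahydro-1H-cyclopenta[c]pyridin-6-yl ester of the 2,4-bis[4-(benzyloxy)-3-methoxyphenyl]cyclobutane-1,3-dicarboxylic acid, via acid chloride 22 (not isolated)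
Conditions: 21, (COCl)2, DMF (cat.), CH2Cl2, 0 °C to rt, evaporate; 12, n-BuLi (1.05 equiv), THF, −78 °C, then 22, −78 to 0 °C
Reagents that add atoms: none
Why: Acyl chloride formation followed by acylation of the lithium alkoxide of 12 (addition–elimination at the acyl carbon) leaves the C6–O bond of the alcohol intact, so the 6R configuration is retained, while the low temperature disfavours ketene formation that could epimerize cyclobutane C1.

Step 14
Reactants: 23 mixed diester (C3 methyl ester; C1 6R amino alcohol ester)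
Product: 25 C3 carboxylic acid of 23 (C1 6R amino alcohol ester retained), via trimethylstannyl ester 24 (not isolated)
Conditions: Me3SnOH (5 equiv), ClCH2CH2Cl, 80 °C; then dilute aqueous HCl to pH 5
Reagents that add atoms: trimethyltin hydroxide, C[Sn](C)(C)O
Why: Trimethyltin hydroxide cleaves the methyl ester under near-neutral conditions by tin-assisted hydroxide delivery, selective for the methyl over the hindered secondary ester and non-epimerizing at C1.

Step 15
Reactants: 25 C3 carboxylic acid (C1 6R amino alcohol ester); 12 (4R,4aR,6R,7R,7aS)-2,4,7-trimethyloctahydro-1H-cyclopenta[c]pyridin-6-ol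
Product: 26 bis(O-benzyl) ether of the target (C3 ester 6S, C1 ester 6R)
Conditions: PPh3, DIAD, THF, 0 °C to rt
Reagents that add atoms: none
Why: Mitsunobu esterification: the carboxylate displaces the oxyphosphonium group at C6 by SN2 from the convex face, inverting the 6R alcohol to the 6S ester required at C3.

Step 16
Reactants: 26 bis(O-benzyl) ether of the target
Product: 27 target CNP0283097.4
Conditions: H2 (1 atm), Pd(OH)2/C, MeOH/AcOH, rt
Reagents that add atoms: none
Why: Hydrogenolysis of the two aryl benzyl ethers over palladium, with acetic acid protonating the amines that would otherwise retard debenzylation, frees the phenols without touching the esters or the cyclobutane.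

Compound list
1 | (R)-3-bromo-2-methylpropan-1-ol | BrC[C@@H](CO)C | starting material
2 | but-2-yn-1-amine | CC#CCN | starting material
3 | (S)-3-(but-2-yn-1-ylamino)-2-methylpropan-1-ol | CC#CCNC[C@@H](CO)C | intermediate
4 | methyl (S)-but-2-yn-1-yl(3-hydroxy-2-methylpropyl)carbamate | CC#CCN(C(=O)OC)C[C@@H](CO)C | intermediate
5 | methyl (S)-but-2-yn-1-yl(2-methyl-3-oxopropyl)carbamate | CC#CCN(C(=O)OC)C[C@@H](C=O)C | intermediate
6 | methyl (R)-but-2-yn-1-yl(2-methylbut-3-en-1-yl)carbamate | CC#CCN(C(=O)OC)C[C@@H](C=C)C | intermediate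
7 | hexacarbonyldicobalt complex of the alkyne of 6 (not isolated) | CC12C3(CN(C(=O)OC)C[C@@H](C=C)C)[Co]1(=C=O)(=C=O)(=C=O)[Co]23(=C=O)(=C=O)=C=O | intermediate
8 | methyl (4R,4aR)-4,7-dimethyl-6-oxo-1,3,4,4a,5,6-hexahydro-2H-cyclopenta[c]pyridine-2-carboxylate | O=C1C[C@H]2C(CN(C(=O)OC)C[C@@H]2C)=C1C | intermediate
9 | methyl (4R,4aR,7S,7aS)-4,7-dimethyl-6-oxooctahydro-2H-cyclopenta[c]pyridine-2-carboxylate (7-epi ketone, not isolated) | O=C1C[C@H]2[C@H](CN(C(=O)OC)C[C@@H]2C)[C@@H]1C | intermediate
10 | methyl (4R,4aR,7R,7aS)-4,7-dimethyl-6-oxooctahydro-2H-cyclopenta[c]pyridine-2-carboxylate | O=C1C[C@H]2[C@H](CN(C(=O)OC)C[C@@H]2C)[C@H]1C | intermediate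
11 | methyl (4R,4aR,6R,7R,7aS)-6-hydroxy-4,7-dimethyloctahydro-2H-cyclopenta[c]pyridine-2-carboxylate (not isolated) | O[C@@H]1C[C@H]2[C@H](CN(C(=O)OC)C[C@@H]2C)[C@H]1C | intermediate
12 | (4R,4aR,6R,7R,7aS)-2,4,7-trimethyloctahydro-1H-cyclopenta[c]pyridin-6-ol | O[C@@H]1C[C@H]2[C@H](CN(C)C[C@@H]2C)[C@H]1C | intermediate
13 | 4-iodo-2-methoxyphenol | COc1cc(I)ccc1O | starting material
14 | 1-(benzyloxy)-4-iodo-2-methoxybenzene | COc1cc(I)ccc1OCc1ccccc1 | intermediate
15 | trans-3-(methoxycarbonyl)cyclobutane-1-carboxylic acid | COC(=O)[C@H]1C[C@H](C(=O)O)C1 | starting material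
16 | quinolin-8-amine | Nc1cccc2cccnc12 | starting material
17 | methyl trans-3-(quinolin-8-ylcarbamoyl)cyclobutane-1-carboxylate | COC(=O)[C@H]1C[C@H](C(=O)Nc2cccc3cccnc23)C1 | intermediate
18 | methyl 2,4-bis[4-(benzyloxy)-3-methoxyphenyl]-3-(quinolin-8-ylcarbamoyl)cyclobutane-1-carboxylate (aryl groups cis to amide, trans to ester) | COc1cc([C@@H]2[C@@H](C(=O)OC)[C@H](c3ccc(OCc4ccccc4)c(OC)c3)[C@@H]2C(=O)Nc2cccc3cccnc23)ccc1OCc1ccccc1 | intermediate
19 | N-(tert-butoxycarbonyl) derivative of 18 | COc1cc([C@@H]2[C@@H](C(=O)OC)[C@H](c3ccc(OCc4ccccc4)c(OC)c3)[C@@H]2C(=O)N(C(=O)OC(C)(C)C)c2cccc3cccnc23)ccc1OCc1ccccc1 | intermediate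
20 | peroxy acid corresponding to 21 (not isolated) | COc1cc([C@@H]2[C@@H](C(=O)OC)[C@H](c3ccc(OCc4ccccc4)c(OC)c3)[C@@H]2C(=O)OO)ccc1OCc1ccccc1 | intermediate
21 | 2,4-bis[4-(benzyloxy)-3-methoxyphenyl]-3-(methoxycarbonyl)cyclobutane-1-carboxylic acid (acid cis to both aryl groups, ester trans) | COc1cc([C@@H]2[C@@H](C(=O)OC)[C@H](c3ccc(OCc4ccccc4)c(OC)c3)[C@@H]2C(=O)O)ccc1OCc1ccccc1 | intermediate
22 | acid chloride of 21 (not isolated) | COc1cc([C@@H]2[C@@H](C(=O)OC)[C@H](c3ccc(OCc4ccccc4)c(OC)c3)[C@@H]2C(=O)Cl)ccc1OCc1ccccc1 | intermediate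
23 | mixed diester: C3 methyl ester, C1 (4R,4aR,6R,7R,7aS)-amino alcohol ester | COc1cc([C@@H]2[C@@H](C(=O)OC)[C@H](c3ccc(OCc4ccccc4)c(OC)c3)[C@@H]2C(=O)O[C@@H]2C[C@H]3[C@H](CN(C)C[C@@H]3C)[C@H]2C)ccc1OCc1ccccc1 | intermediate
24 | C3 trimethylstannyl ester of 25 (not isolated) | COc1cc([C@@H]2[C@@H](C(=O)O[Sn](C)(C)C)[C@H](c3ccc(OCc4ccccc4)c(OC)c3)[C@@H]2C(=O)O[C@@H]2C[C@H]3[C@H](CN(C)C[C@@H]3C)[C@H]2C)ccc1OCc1ccccc1 | intermediate
25 | C3 carboxylic acid with C1 (4R,4aR,6R,7R,7aS)-amino alcohol ester | COc1cc([C@@H]2[C@@H](C(=O)O)[C@H](c3ccc(OCc4ccccc4)c(OC)c3)[C@@H]2C(=O)O[C@@H]2C[C@H]3[C@H](CN(C)C[C@@H]3C)[C@H]2C)ccc1OCc1ccccc1 | intermediate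
26 | bis(O-benzyl) ether of the target | COc1cc([C@@H]2[C@@H](C(=O)O[C@H]3C[C@H]4[C@H](CN(C)C[C@@H]4C)[C@H]3C)[C@H](c3ccc(OCc4ccccc4)c(OC)c3)[C@@H]2C(=O)O[C@@H]2C[C@H]3[C@H](CN(C)C[C@@H]3C)[C@H]2C)ccc1OCc1ccccc1 | intermediate
27 | CNP0283097.4 | COc1cc([C@@H]2[C@@H](C(=O)O[C@H]3C[C@H]4[C@H](CN(C)C[C@@H]4C)[C@H]3C)[C@H](c3ccc(O)c(OC)c3)[C@@H]2C(=O)O[C@@H]2C[C@H]3[C@H](CN(C)C[C@@H]3C)[C@H]2C)ccc1O | target

Total step count: 16. Longest linear sequence: 11 steps (steps 1 to 7, then 13 to 16).

Steps most likely to fail

Step 5. Alkene insertion across the six-membered tether may be slow, so that the cobalt complex decomposes or oligomerizes before cyclization, and the C4 methyl may discriminate the alkene faces only moderately. The fallback sets out from enyne 6 and builds the same bicycle by an early-metal metallacycle: Cp2ZrCl2 and n-BuLi (2 equiv) in THF at −78 °C to rt should give the zirconabicycle F1, whose reversible formation favours the isomer with the C4 methyl trans to C5. Carbonylation under CO (1 atm) and acidic work-up would then release enone 8, where the route is rejoined.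

Step 13. Acyl transfer to the carboxyl flanked by two cis aryl groups may be sluggish, and deprotonation of the acid chloride to a ketene would then compete and erode the cis configuration at cyclobutane C1. The fallback forms the same ester bond by O-alkylation with inversion in place of acyl transfer. It sets out from alcohol 12, which is inverted at C6 by a Mitsunobu reaction with 4-nitrobenzoic acid (PPh3, DIAD, THF) to the 6S 4-nitrobenzoate F2. Methanolysis (K2CO3, MeOH) gives the 6S alcohol F3, and a Mitsunobu coupling of acid 21 with F3 should give 23, where the route is rejoined.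

Step 15. Elimination of the activated alcohol or slow SN2 displacement at C6 next to the C7 methyl may win, aggravated by the zwitterionic nature of acid 25. The fallback switches to acyl transfer with retention. It sets out from 12, which is converted as above into the 6S 4-nitrobenzoate F4 and then the 6S alcohol F5. Acid 25 is then activated as the mixed anhydride (2,4,6-trichlorobenzoyl chloride, Et3N, then DMAP, toluene) and acylates F5 to give 26, where the route is rejoined. The C3 carboxyl is trans to both aryl groups, so it is the less hindered one and its configuration is the thermodynamically stable one.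

Further compounds
F1 | step 5 | zirconabicycle from 6: 2-(methoxycarbonyl)-aza-tethered bis(cyclopentadienyl)zirconacyclopentene, (4R,4aR) | [Zr]1(C2C=CC=C2)(C2C=CC=C2)C[C@H]2C(CN(C(=O)OC)C[C@@H]2C)=C1C
F2 | step 13 | (4R,4aR,6S,7R,7aS)-2,4,7-trimethyloctahydro-1H-cyclopenta[c]pyridin-6-yl 4-nitrobenzoate | O=C(O[C@H]1C[C@H]2[C@H](CN(C)C[C@@H]2C)[C@H]1C)c1ccc(cc1)[N+](=O)[O-]
F3 | step 13 | (4R,4aR,6S,7R,7aS)-2,4,7-trimethyloctahydro-1H-cyclopenta[c]pyridin-6-ol | O[C@H]1C[C@H]2[C@H](CN(C)C[C@@H]2C)[C@H]1C
F4 | step 15 | (4R,4aR,6S,7R,7aS)-2,4,7-trimethyloctahydro-1H-cyclopenta[c]pyridin-6-yl 4-nitrobenzoate | O=C(O[C@H]1C[C@H]2[C@H](CN(C)C[C@@H]2C)[C@H]1C)c1ccc(cc1)[N+](=O)[O-]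
F5 | step 15 | (4R,4aR,6S,7R,7aS)-2,4,7-trimethyloctahydro-1H-cyclopenta[c]pyridin-6-ol | O[C@H]1C[C@H]2[C@H](CN(C)C[C@@H]2C)[C@H]1C
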